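Which flask holds the most homo product at 25 h, and how far is it then from where the books close?

| setting | Saturday's | Friday's | Sunday's | Tuesday's | east | north | north-east | north-west | south |
|---|---|---|---|---|---|---|---|---|---|
| starting material | 30 mM | 30 mM | 30 mM | 60 mM | 30 mM (fed, over 20 h) | 30 mM | 30 mM | 30 mM | 30 mM |
| partner | 39 mM | 39 mM | 39 mM | 39 mM | 39.0 mM | 39.0 mM | 39.0 mM | 39.0 mM (fed, over 20 h) | 39.0 mM (in portions, 5, over 20 h) |
| protic impurity | 30 mM | 42 mM | 66 mM | 30 mM | 30.0 mM | 30.0 mM | 30.0 mM | 30.0 mM | 30.0 mM |
| temperature | 105 °C | 116 °C | 105 °C | 116 °C | 110 °C |  | 110 °C |  | 110 °C |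
| remark | run made earlier | run made earlier | run made earlier | run made earlier | all else is in the flask from the start; the feed brings no volume worth counting | everything together at the start at 90 °C, warmed to 110 °C at 20 h | everything together at the start | the addition at 90 °C, then warmed to 110 °C; the feed brings no volume worth counting | first portion at the start, last at 20 h |
| time |  |  |  |  | 25 h | 25 h | 25 h | 25 h | 25 h |

| run | time / h | homo product / % | target / % |
|---|---|---|---|
| Saturday's | 1.33 | 0 | 0 |
| Saturday's | 3.00 | 3 | 1 |
| Saturday's | 6.00 | 5 | 2 |
| Saturday's | 15.0 | 22 | 10 |
| Friday's | 4.00 | 15 | 4 |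
| Friday's | 8.00 | 34 | 7 |
| Friday's | 12.0 | 46 | 7 |
| Friday's | 15.0 | 51 | 9 |
| Sunday's | 1.33 | 0 | 0 |
| Sunday's | 3.00 | 1 | 0 |
| Sunday's | 6.00 | 4 | 0 |
| Sunday's | 15.0 | 22 | 3 |
| Tuesday's | 2.00 | 12 | 3 |
| Tuesday's | 5.00 | 29 | 6 |
| Tuesday's | 10.0 | 55 | 11 |
| Tuesday's | 15.0 | 65 | 11 |

(scatter of a reading: 1.5 percentage points)

- the flask that comes out highest in amount of homo product, in percent of the starting material charged, or "all alike" when all lie within 1.5 percentage points (east / north / north-east / north-west / south / all alike)
- homo product at the end, in percent of the starting material charged, east
- homo product at the end, in percent of the starting material charged, north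
- homo product at the end, in percent of the starting material charged, north-east
- homo product at the end, in percent of the starting material charged, north-west
- homo product at the end, in percent of the starting material charged, south

- percentages count the starting material that a species holds: one homo product counts as two

I keep the books on partner and count everything in fractions of the starting material charged. Saturday's and Sunday's runs differ in impurity, 30 mM against 66 mM. At 15.0 h both read 22 % homo product, but target falls from 10 % to 3 %. So I take it that impurity destroys partner.

The entries are these. Partner comes in at 1.30 of the charge. Impurity, counted one for one, takes 1.00. That leaves 30.0 %, the free-partner share: partner left over after impurity, per starting material charged. It is below the charge, so partner is the limiting reagent for target. Starting material that target doesn't take ends as homo product, so the books close near 70.0 % homo product.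

Tuesday's share is 15.0 %, and its target reads 11 % and then 11 %, flat and below that entry. Friday's books go negative, yet target reads 9 %, so the one-for-one count is rough.

East, north, north-east, north-west and south carry the same charges, so the free-partner share is the same for each. South gets its partner in 5 portions over 20 h, so part of it comes in later than in north-east. I rank south above north-east, then east, and put the flasks held at 90 °C last.

The forecast gives south 49.5 %, north-east 48 %, east 36 %, north-west 20 % and north 19 %: “Dosing partner slightly lowers target, so south edges north-east, though this is nearly a tie.”

The flasks give south 55.0 %, north-east 47.4 %, east 27.7 %, north-west 16.7 % and north 16.2 %.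

    open intermediate + second intermediate → target (k = 8.00 × 10⁻⁴ /M/s, Ea = 72.0 kJ/mol)
    partner → second intermediate (k = 6.50 × 10⁻⁵ /s, Ea = 125 kJ/mol)
    partner + protic impurity → quenched reagent (k = 0.0280 /M/s, Ea = 72.0 kJ/mol)
    partner → decomposed reagent (k = 5.80 × 10⁻⁶ /s, Ea = 117 kJ/mol)
    2 open intermediate → homo product (k = 3.70 × 10⁻⁴ /M/s, Ea = 96.0 kJ/mol)
    starting material ⇌ open intermediate (K = 17.0, k = 8.20 × 10⁻⁵ /s, Ea = 129 kJ/mol, ΔH = −53.0 kJ/mol)
    (constants at 110 °C)

South has not come to rest at 25 h. Its open intermediate still holds 34.8 %. Its partner side holds target 7.80 %, second intermediate 19.4 % of the charge, unused partner 3.28 % of the charge and decomposed reagent 2.43 % of the charge. Together that is 33.0 %, against the share of 30.0 %, and in south quenched reagent stands at 29.1 mM, with 3.0 % of the protic impurity's own charge left. At 250 h south reads 73.2 % homo product, 18 percentage points further on and above the 70.0 % of the books. North climbs from 16.2 % to 70.4 % at 250 h, level with the 70.0 %.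

The numbers in the tables were generated by integration with made-up constants; noise was put on by code.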